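## The problem

The target is an unsymmetrical 7,7'-linked dimer: rings A and B (C1–C8a) form a fully aromatic 2-acetyl-1,8-dihydroxy-3-methylnaphthalene, and rings C and D (C1'–C8a') form its 1',2'-dihydro-1'-hydroxy counterpart. The two halves differ only in the oxidation level of one ring, so they have to be distinguished by the way they are built, not by a late differentiation. The only stereocentres are C1' (S, benzylic carbinol) and C2' (R, acetyl-bearing), trans to each other, and together they are a cyclic aldol. C2' is α to a ketone and allylic, so it can epimerize into the trans arrangement but cannot set C1'; C1' has no neighbouring stereocentre and must take its configuration from a chiral catalyst or reagent. The ring-D β-hydroxy ketone loses water to a naphthalene with acid or base and can undergo retro-aldol cleavage, and the 1,8-dihydroxynaphthalene is prone to oxidation. Ring D therefore has to be closed last, under near-neutral conditions, with no protecting group left to remove. Regiochemically, the C2 acetyl group sits between C1–OH and C3–CH3, ring C carries four contiguous substituents (C7' aryl, C8' OH, C8a'–C1', C4a'–C4'), and the C7–C7' axis has only two ortho substituents and poses no atropisomer problem. The feature that opens the key step is ring B: the ring-C aryl group sits on C7 beside the C8 hydroxyl while C5 and C6 are unsubstituted. This is the pattern formed when a ring-A ortho-toluate (ester carbon becoming C8, benzylic methyl becoming C5) is annulated with a C6=C7 unit that carries the aryl group and a sulfonyl group on C7, the sulfonyl group leaving as sulfinate on aromatization.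

## Retrosynthesis

**C1'–C2' (aldol bond of ring D).** Cutting this bond turns target 20 into the achiral keto aldehyde 18, an isomer of 20. The last step is then an isomerization that creates both stereocentres and is followed by no deprotection. Cutting C3'=C4' or the biaryl bond first would leave the fragile aldol in place through further steps. The forward reaction needs a chiral secondary amine to convert the enone arm of 18 into dienamine 19 and to direct its α-carbon to one face of the aldehyde, trans-selectively and without onward dehydration.

**C2'=C3' (enone of the arm).** Cutting the trisubstituted alkene of 18 by cross-metathesis gives the methallyl aldehyde 16 and but-3-en-2-one 17. The alternative, olefination of an arylacetone, would need a stabilized ylide to attack an enolizable ketone beside a free aldehyde. Metathesis is neutral, so the aldehyde and the acidic C4' methylene of 18 should not meet base before the catalyst of the last step. The forward reaction needs a ruthenium carbene to engage a 1,1-disubstituted alkene.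

**C8a'–C1' (formyl group).** Removing the aldehyde carbon of 16 gives phenol 15. In 15 the only free position ortho to any hydroxyl is C8a', because C2 and C7 are substituted, so an ortho-specific phenol formylation has no regiochemical choice. The forward reaction must tolerate the aryl methyl ketone and the methallyl group.

**C4a'–C4' (arm attachment).** Cutting the benzylic bond of 15 gives aryl chloride 13 and the methallylboronate 14. The coupling is placed before the formylation because an allylboronate would add to the aldehyde. It is placed after all Lewis-acid steps because the alkene would not survive them.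

**C2–acetyl bond and two O–methyl bonds.** Triol 13 is traced to its ring-C methyl ether 12, then to diol 11 by removing the acetyl group, and then to the key-step product 10 by restoring the C1 methyl ether. The order serves the acylation. In 11 the C1 hydroxyl is free and C2 is its only open ortho position, while the ring-C oxygen is still masked, so ring C cannot be acylated. The forward steps need a chelation-assisted cleavage of the C1 ether (peri to the C8 hydroxyl), an ortho-directed acylation, and a final ether cleavage.

**C5–C6 and C7–C8 (ring B, key disconnection).** Cutting both bonds of ring B in 10 gives toluate 4 and the α-aryl vinyl sulfone 8; the keto sulfone 9 is the cyclized intermediate. The neighbouring choice is a biaryl cross-coupling at C7–C7'. That would need a 7-halo-1,8-dioxygenated naphthalene, whose halogenation ortho to the naphthol competes with para attack, and a coupling between two ortho-oxygenated carbons. The annulation instead places the aryl group on C7 and the hydroxyl on C8 by construction and reduces 10 to two benzene derivatives. The forward reaction needs lateral metalation of 4 at the methyl ortho to the ester, conjugate addition to the CH2 terminus of 8, acylation of the resulting sulfonyl carbanion on the ester, and loss of sulfinate.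

**The two fragments.** Toluate 4 comes from acid 3 by double methylation, 3 from aldehyde 2 by oxidation, and 2 from 3,5-dimethylphenol 1 by ortho-formylation (both ortho positions are equivalent). Sulfone 8 comes from enol triflate 6 and sodium benzenesulfinate 7 by C–S coupling, and 6 from ketone 5. The chlorine of 5 is the later handle for C4'.

## Roads not taken

**Alternative 1:** Ring D is cut across C1'–C2' and C3'–C4' as a Diels–Alder adduct with a temporary C1'–O–C4' bridge. In the forward direction the ring-C isobenzofuran A3 would add to (Z)-4-bromopent-3-en-2-one A2 under a chiral oxazaborolidinium Lewis acid activated by AlBr3, giving the oxygen-bridged adduct A1. Reductive opening of the bridge with loss of bromide would set C3'=C4' and free C1'–OH, and removal of the three allyl groups would lead to 20.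
- Merits: both ring-D carbon–carbon bonds and both stereocentres form in one catalytic step, and an endo acetyl group translates directly into the trans relation.
- Weak points: A3 is a reactive, short-lived diene that must be generated on a fully functionalized biaryl. A2 is a β,β-disubstituted enone and a poor dienophile that must form a quaternary C–Br centre. The orientation of the unsymmetrical diene towards the dienophile is not secured. Three allyl ethers must be removed after the sensitive aldol is exposed, and the biaryl bond still has to be made separately.
- Comparison: the rigid cycloaddition transition state is a better-understood source of absolute configuration than the amine-catalysed closure of the chosen plan. Against this the chosen plan offers a stable, isolable precursor for the stereo-defining step, ring-D regiochemistry fixed by the positions of the formyl group and the arm, and no deprotection at the end.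

**Alternative 2:** Both halves are cut at their C1–C2 aldol bonds, so the precursor is the symmetrical bis(enone) dialdehyde A5. A chiral amine (proline or a cinchona-derived primary amine salt) would convert both arms into dienamines and close two rings at once to the C2-symmetric bis-aldol A4. Oxidation of one carbinol to the ketone, which tautomerizes to the naphthol, would then give 20.
- Merits: it is the shortest route on paper, A5 is available by a homocoupling, and a double asymmetric closure enriches the enantiomeric purity of the C2-symmetric product.
- Weak points: the two rings of A4 are homotopic, so mono-oxidation is at best statistical. The oxidized half is a more electron-rich naphthalenediol than the starting material and invites over-oxidation. Dehydration of either ring competes with oxidation and would give a deoxygenated naphthalene. The unproven aldol closure must also succeed twice.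
- Comparison: this road is clearly better in step count and use of symmetry. The chosen plan is longer but never has to differentiate two identical rings, because ring B is built aromatic from the outset, and it runs the aldol closure once, as the last operation.

**Alternative 3:** Ring D is cut at C3'=C4'. An anti-selective aldol addition of an enolate of 4-methylpent-4-en-2-one A8 to the ortho-vinyl biaryl aldehyde A9 would give diene A7. The second-generation Grubbs catalyst would join the vinyl and isopropenyl groups with loss of ethene to give the bis-silyl ether A6, and desilylation would give 20.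
- Merits: ring-closing metathesis to a six-membered styrenyl alkene is dependable, and the stereocentres come from an intermolecular, reagent-controlled aldol, a well-precedented reaction class.
- Weak points: an anti- and enantioselective aldol of a simple methyl ketone such as A8 has no auxiliary to rely on, and its β,γ-alkene tends to move into conjugation. A7 must survive ruthenium catalysis without retro-aldol or dehydration. Fluoride treatment of A6 exposes the finished aldol to base. A9 itself needs a biaryl synthesis plus vinyl, formyl and silyl groups in place.
- Comparison: this road is safer in the ring closure itself and more predictable in relative configuration. The chosen plan has an atom-economical last step with no protecting groups, stereocentres made in the final operation so nothing can erode them, and a convergent construction of the biaryl.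

Key step: step 6

Remark: the C7–C7' axis bears only two ortho substituents (both hydroxyl) and is taken to rotate freely, consistent with a target that defines no axial configuration.

## Route

Step 1
Reactants: 1 3,5-dimethylphenol
Product: 2 2-hydroxy-4,6-dimethylbenzaldehyde
Conditions: MgCl2, Et3N, (CH2O)n, MeCN, reflux; aq. HCl
Reagents that add atoms: paraformaldehyde, as formaldehyde (C=O)
Why: Casnati–Skattebøl ortho-formylation; the magnesium phenoxide delivers formaldehyde to the ortho carbon through a six-membered chelate and a second formaldehyde accepts hydride; the two ortho positions of 1 are equivalent and the para position is not reached by this mechanism.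

Step 2
Reactants: 2 2-hydroxy-4,6-dimethylbenzaldehyde
Product: 3 2-hydroxy-4,6-dimethylbenzoic acid
Conditions: NaClO2, NaH2PO4, 2-methylbut-2-ene, t-BuOH/H2O, 0 °C → rt
Reagents that add atoms: sodium chlorite ([Na+].[O-]Cl=O)
Why: Pinnick oxidation; chlorous acid oxidizes the aldehyde selectively and the alkene scavenger intercepts hypochlorous acid so that the activated phenol ring should not be chlorinated.

Step 3
Reactants: 3 2-hydroxy-4,6-dimethylbenzoic acid
Product: 4 methyl 2-methoxy-4,6-dimethylbenzoate
Conditions: MeI, K2CO3, DMF, 60 °C
Reagents that add atoms: iodomethane (CI)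
Why: double O-alkylation (carboxylate alkylation and Williamson ether synthesis); alkylating the carboxylate avoids acid-catalysed esterification of a doubly ortho-substituted acid.

Step 4
Reactants: 5 1-(4-chloro-2-methoxyphenyl)ethan-1-one
Product: 6 1-(4-chloro-2-methoxyphenyl)ethenyl trifluoromethanesulfonate
Conditions: KN(SiMe3)2, PhNTf2, THF, −78 °C
Reagents that add atoms: N-phenylbis(trifluoromethanesulfonimide) (O=S(=O)(N(c1ccccc1)S(=O)(=O)C(F)(F)F)C(F)(F)F)
Why: O-triflation of the potassium enolate of a methyl ketone; there is only one enolizable position and the aryl chloride and ether are inert.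

Step 5
Reactants: 6 1-(4-chloro-2-methoxyphenyl)ethenyl trifluoromethanesulfonate; 7 sodium benzenesulfinate
Product: 8 4-chloro-2-methoxy-1-[1-(phenylsulfonyl)ethenyl]benzene
Conditions: Pd(OAc)2 (cat.), Xantphos, n-Bu4NCl, toluene, 80 °C
Reagents that add atoms: none
Why: palladium-catalysed C–S cross-coupling of an alkenyl triflate with a sulfinate salt (oxidative addition of C–OTf to zerovalent palladium formed in situ, S-bound sulfinate, reductive elimination); the aryl chloride undergoes oxidative addition far more slowly with this ligand and should remain.

Step 6
Reactants: 4 methyl 2-methoxy-4,6-dimethylbenzoate; 8 4-chloro-2-methoxy-1-[1-(phenylsulfonyl)ethenyl]benzene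
Product: 10 2-(4-chloro-2-methoxyphenyl)-8-methoxy-6-methylnaphthalen-1-ol, via keto sulfone 9 (not isolated)
Conditions: LiN(i-Pr)2 (1.05 equiv), THF, −78 °C; 8, −78 → 0 °C; KOt-Bu, 0 → 40 °C; aq. NH4Cl
Reagents that add atoms: none
Why: Proposed new method: LiN(i-Pr)2 deprotonates the 6-methyl group of benzoate 4 (the future C5), which lies ortho to the ester and gives the ester-stabilized ortho-quinodimethane enolate, and this benzylic anion adds to the CH2 terminus of 8, forming C5–C6 and an α-aryl α-sulfonyl carbanion at C7. That carbanion acylates on the ester in a 6-exo-trig Claisen step (C7–C8, closing ring B) to give the non-enolizable keto sulfone 9; KOt-Bu then removes a C6 hydrogen with loss of benzenesulfinate, and the resulting 4H-naphthalen-1-one tautomerizes to the naphtholate, which makes the sequence irreversible. The closest known reaction type is the Staunton–Weinreb toluate-anion Michael–Claisen annulation, combined with the sulfinate-loss aromatization of Hauser-type sulfone annulations and the acylation of sulfonyl carbanions by esters; an α-aryl vinyl sulfone has not been shown as the two-carbon partner. No stereocentre remains, since the quaternary centre of racemic 9 is destroyed on elimination. The step needs lateral metalation at the ortho methyl and not at the para methyl or the ring, which the coordinating ester secures, and a single direction of conjugate addition, which the sulfonyl group secures. Only one equivalent of amide base is used so that the acidic ring-C hydrogen between OMe and Cl of 8 is not metalated.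

Step 7
Reactants: 10 2-(4-chloro-2-methoxyphenyl)-8-methoxy-6-methylnaphthalen-1-ol
Product: 11 2-(4-chloro-2-methoxyphenyl)-6-methylnaphthalene-1,8-diol
Conditions: BCl3, CH2Cl2, −78 → 0 °C; H2O
Reagents that add atoms: none
Why: chelation-assisted ether cleavage; BCl3 first forms the aryloxyborane at the free hydroxyl, whose boron is held beside the peri methoxy oxygen in a six-membered chelate, so chloride removes that methyl group at low temperature while the unassisted ring-C anisole should remain.

Step 8
Reactants: 11 2-(4-chloro-2-methoxyphenyl)-6-methylnaphthalene-1,8-diol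
Product: 12 1-[7-(4-chloro-2-methoxyphenyl)-1,8-dihydroxy-3-methylnaphthalen-2-yl]ethan-1-one
Conditions: AcCl, TiCl4, PhCl, 90 °C; aq. HCl
Reagents that add atoms: acetyl chloride (CC(Cl)=O)
Why: TiCl4-mediated ortho-acylation of a phenol (Friedel–Crafts/Fries manifold); the titanium aryloxide delivers the acyl group to the ortho carbon, and C2 is the only free ortho position of the two hydroxyl groups because C7 is occupied; the ring-C oxygen is still a methyl ether on a chlorine-deactivated ring and should not compete.

Step 9
Reactants: 12 1-[7-(4-chloro-2-methoxyphenyl)-1,8-dihydroxy-3-methylnaphthalen-2-yl]ethan-1-one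
Product: 13 1-[7-(4-chloro-2-hydroxyphenyl)-1,8-dihydroxy-3-methylnaphthalen-2-yl]ethan-1-one
Conditions: BBr3, CH2Cl2, −78 °C → rt; H2O
Reagents that add atoms: none
Why: BBr3 cleavage of the remaining aryl methyl ether through the bromoborane–ether adduct; the aryl ketone, aryl chloride and biaryl are inert to these conditions.

Step 10
Reactants: 13 1-[7-(4-chloro-2-hydroxyphenyl)-1,8-dihydroxy-3-methylnaphthalen-2-yl]ethan-1-one; 14 4,4,5,5-tetramethyl-2-(2-methylprop-2-en-1-yl)-1,3,2-dioxaborolane
Product: 15 1-{1,8-dihydroxy-7-[2-hydroxy-4-(2-methylprop-2-en-1-yl)phenyl]-3-methylnaphthalen-2-yl}ethan-1-one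
Conditions: Pd(OAc)2 (cat.), SPhos, K3PO4, THF/H2O, 60 °C
Reagents that add atoms: none
Why: Suzuki–Miyaura allyl–aryl coupling; the symmetrical 2-methylallyl group removes any α/γ ambiguity, an electron-rich biarylphosphine enables oxidative addition of the electron-rich aryl chloride, and the coupling is run before the aldehyde exists because allylboronates add to aldehydes, whereas the hindered chelated ketone is far less reactive.

Step 11
Reactants: 15 1-{1,8-dihydroxy-7-[2-hydroxy-4-(2-methylprop-2-en-1-yl)phenyl]-3-methylnaphthalen-2-yl}ethan-1-one
Product: 16 3-(7-acetyl-1,8-dihydroxy-6-methylnaphthalen-2-yl)-2-hydroxy-6-(2-methylprop-2-en-1-yl)benzaldehyde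
Conditions: MgCl2, Et3N, (CH2O)n, MeCN, 70 °C; cold dilute HCl
Reagents that add atoms: paraformaldehyde, as formaldehyde (C=O)
Why: Casnati–Skattebøl ortho-formylation; only a magnesium phenoxide with a free ortho carbon can react, and C8a' is the single such position because C2 and C7 are substituted, so the aldehyde can only enter between the ring-C hydroxyl and the methallyl-bearing carbon.

Step 12
Reactants: 16 3-(7-acetyl-1,8-dihydroxy-6-methylnaphthalen-2-yl)-2-hydroxy-6-(2-methylprop-2-en-1-yl)benzaldehyde; 17 but-3-en-2-one
Product: 18 3-(7-acetyl-1,8-dihydroxy-6-methylnaphthalen-2-yl)-2-hydroxy-6-[(2E)-2-methyl-4-oxopent-2-en-1-yl]benzaldehyde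
Conditions: 17 (excess), second-generation Hoveyda–Grubbs catalyst RuCl2(=CH-C6H4-2-O-i-Pr)(H2IMes) (cat.), CH2Cl2, 40 °C
Reagents that add atoms: none
Why: olefin cross-metathesis of a 1,1-disubstituted alkene with an electron-poor vinyl ketone in excess, a known route to trisubstituted enones with N-heterocyclic-carbene ruthenium catalysts; neither partner homodimerizes readily, ethene is lost, the conditions are neutral so the aldehyde and the acidic C4' methylene are left alone, and the Z isomer of 18 would feed the same dienamine in step 13.

Step 13
Reactants: 18 3-(7-acetyl-1,8-dihydroxy-6-methylnaphthalen-2-yl)-2-hydroxy-6-[(2E)-2-methyl-4-oxopent-2-en-1-yl]benzaldehyde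
Product: 20 1-[(1S,2R)-7-(7-acetyl-1,8-dihydroxy-6-methylnaphthalen-2-yl)-1,8-dihydroxy-3-methyl-1,2-dihydronaphthalen-2-yl]ethan-1-one, via dienamine 19 (not isolated)
Conditions: D-proline (30 mol %), DMSO, rt
Reagents that add atoms: none
Why: Proposed new method: D-proline should condense with the methyl ketone of the arm to an iminium ion whose acidic benzylic C4' hydrogens are lost to give the linear dienamine 19; its α-carbon (C2') is the only nucleophilic site that can reach the aldehyde through a six-membered ring (γ-attack would close a four-membered ring), so a 6-enolexo addition forms C1'–C2' and hydrolysis releases the catalyst. The closest known reaction types are the proline-catalysed 6-enolexo aldolization of dicarbonyl compounds and α-functionalization of enone-derived dienamines. The (E)-enamine with the aryl group anti to the enamine carbon places hydroxyl and acetyl trans, and in the enamine–carboxylic acid transition-state model, in which the acid hydrogen-bonds to the aldehyde oxygen, the D-catalyst is expected to give (1'S,2'R), the mirror image of the sense that L-proline gives with cyclohexanone and aryl aldehydes.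

## Compound list

1 | 3,5-dimethylphenol | Cc1cc(C)cc(O)c1 | starting material
2 | 2-hydroxy-4,6-dimethylbenzaldehyde | Cc1cc(C)c(C=O)c(O)c1 | intermediate
3 | 2-hydroxy-4,6-dimethylbenzoic acid | Cc1cc(C)c(C(=O)O)c(O)c1 | intermediate
4 | methyl 2-methoxy-4,6-dimethylbenzoate | COC(=O)c1c(C)cc(C)cc1OC | intermediate
5 | 1-(4-chloro-2-methoxyphenyl)ethan-1-one | CC(=O)c1ccc(Cl)cc1OC | starting material
6 | 1-(4-chloro-2-methoxyphenyl)ethenyl trifluoromethanesulfonate | C=C(OS(=O)(=O)C(F)(F)F)c1ccc(Cl)cc1OC | intermediate
7 | sodium benzenesulfinate | [Na+].[O-]S(=O)c1ccccc1 | starting material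
8 | 4-chloro-2-methoxy-1-[1-(phenylsulfonyl)ethenyl]benzene | C=C(c1ccc(Cl)cc1OC)S(=O)(=O)c1ccccc1 | intermediate
9 | 2-(4-chloro-2-methoxyphenyl)-8-methoxy-6-methyl-2-(phenylsulfonyl)-3,4-dihydronaphthalen-1(2H)-one (racemic) | COc1cc(C)cc2CCC(c3ccc(Cl)cc3OC)(S(=O)(=O)c3ccccc3)C(=O)c12 | intermediate
10 | 2-(4-chloro-2-methoxyphenyl)-8-methoxy-6-methylnaphthalen-1-ol | COc1cc(C)cc2ccc(-c3ccc(Cl)cc3OC)c(O)c12 | intermediate
11 | 2-(4-chloro-2-methoxyphenyl)-6-methylnaphthalene-1,8-diol | Oc1cc(C)cc2ccc(-c3ccc(Cl)cc3OC)c(O)c12 | intermediate
12 | 1-[7-(4-chloro-2-methoxyphenyl)-1,8-dihydroxy-3-methylnaphthalen-2-yl]ethan-1-one | CC(=O)c1c(C)cc2ccc(-c3ccc(Cl)cc3OC)c(O)c2c1O | intermediate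
13 | 1-[7-(4-chloro-2-hydroxyphenyl)-1,8-dihydroxy-3-methylnaphthalen-2-yl]ethan-1-one | CC(=O)c1c(C)cc2ccc(-c3ccc(Cl)cc3O)c(O)c2c1O | intermediate
14 | 4,4,5,5-tetramethyl-2-(2-methylprop-2-en-1-yl)-1,3,2-dioxaborolane | CC(=C)CB1OC(C)(C)C(C)(C)O1 | starting material
15 | 1-{1,8-dihydroxy-7-[2-hydroxy-4-(2-methylprop-2-en-1-yl)phenyl]-3-methylnaphthalen-2-yl}ethan-1-one | CC(=O)c1c(C)cc2ccc(-c3ccc(CC(C)=C)cc3O)c(O)c2c1O | intermediate
16 | 3-(7-acetyl-1,8-dihydroxy-6-methylnaphthalen-2-yl)-2-hydroxy-6-(2-methylprop-2-en-1-yl)benzaldehyde | CC(=O)c1c(C)cc2ccc(-c3ccc(CC(C)=C)c(C=O)c3O)c(O)c2c1O | intermediate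
17 | but-3-en-2-one | CC(=O)C=C | starting material
18 | 3-(7-acetyl-1,8-dihydroxy-6-methylnaphthalen-2-yl)-2-hydroxy-6-[(2E)-2-methyl-4-oxopent-2-en-1-yl]benzaldehyde | CC(=O)/C=C(\C)Cc1ccc(-c2ccc3cc(C)c(C(C)=O)c(O)c3c2O)c(O)c1C=O | intermediate
19 | (2R)-1-{(2E,4Z)-5-[4-(7-acetyl-1,8-dihydroxy-6-methylnaphthalen-2-yl)-2-formyl-3-hydroxyphenyl]-4-methylpenta-2,4-dien-2-yl}pyrrolidine-2-carboxylic acid | C/C(N1CCC[C@@H]1C(O)=O)=C\C(C)=C/c1ccc(-c2ccc3cc(C)c(C(C)=O)c(O)c3c2O)c(O)c1C=O | intermediate
20 | 1-[(1S,2R)-7-(7-acetyl-1,8-dihydroxy-6-methylnaphthalen-2-yl)-1,8-dihydroxy-3-methyl-1,2-dihydronaphthalen-2-yl]ethan-1-one | CC(=O)c1c(C)cc2ccc(-c3ccc4c(c3O)[C@@H](O)[C@H](C(C)=O)C(C)=C4)c(O)c2c1O | target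

## Step count and risks

Total: 13 steps. Longest linear sequence: 11 steps (steps 1–3 and 6–13, from 1).

**Step 6 (key step, proposed new method).** The most likely failure is that the hindered tertiary sulfonyl carbanion does not acylate on the doubly ortho-substituted ester. The sequence then stops at the open conjugate adduct, or the carbanion adds to more vinyl sulfone. Loss of sulfinate may also stall, because the C6 hydrogens are not activated and the elimination is not an E1cB process. The fallback builds ring B and the C7–aryl bond separately with known reactions, setting out from 4 and returning at 10.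
- The lithiated toluate of 4 is combined with tert-butyl acrylate in a Michael–Dieckmann annulation to give tert-butyl 8-methoxy-6-methyl-1-oxo-1,2,3,4-tetrahydronaphthalene-2-carboxylate F1.
- Trifluoroacetic acid removes the ester with decarboxylation to 8-methoxy-6-methyl-3,4-dihydronaphthalen-1(2H)-one F2.
- Palladium-catalysed ketone α-arylation (Pd(OAc)2, a bulky phosphine, NaOt-Bu) with commercial 1-bromo-4-chloro-2-methoxybenzene, whose bromide reacts in preference to the chloride, gives 2-(4-chloro-2-methoxyphenyl)-8-methoxy-6-methyl-3,4-dihydronaphthalen-1(2H)-one F3.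
- Dehydrogenation with DDQ in hot dioxane aromatizes F3 to 10.

**Step 13 (proposed new method).** The most likely failures are insufficient facial discrimination in the ring closure (low enantiomeric purity, or the opposite sense to that predicted), a racemic background cyclization promoted by the acidic phenols, and loss of water from the aldol through its own enamine, which would aromatize ring D. The fallback gives up catalyst control. Setting out from 18, the aldol addition is run under classical achiral conditions for intramolecular ketone–aldehyde aldol additions (pyrrolidinium acetate, or catalytic K2CO3 in MeOH at low temperature). The base-labile C2' centre settles trans, giving the racemate, that is 20 together with its enantiomer 1-[(1R,2S)-7-(7-acetyl-1,8-dihydroxy-6-methylnaphthalen-2-yl)-1,8-dihydroxy-3-methyl-1,2-dihydronaphthalen-2-yl]ethan-1-one F4. The two are separated by preparative HPLC on a chiral stationary phase, which returns the route at 20.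

**Step 11.** Under MgCl2/Et3N, formaldehyde may also be taken up at the methyl group of the chelated aryl ketone. Substitution at the crowded position between the hydroxyl and the methallyl-bearing carbon may be slow. The new magnesium-bound aldehyde may close onto the methallyl group in a carbonyl-ene reaction. The fallback generates the aldehyde without base and without a Lewis-acidic metal, setting out from 15 and returning at 16.
- Boronic acid-templated ortho-hydroxymethylation (PhB(OH)2, paraformaldehyde, catalytic propionic acid, toluene, water removal) gives 1-{1,8-dihydroxy-3-methyl-7-[5-(2-methylprop-2-en-1-yl)-2-phenyl-4H-1,3,2-benzodioxaborinin-8-yl]naphthalen-2-yl}ethan-1-one F5.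
- Exchange with propane-1,3-diol frees 1-{1,8-dihydroxy-7-[2-hydroxy-3-(hydroxymethyl)-4-(2-methylprop-2-en-1-yl)phenyl]-3-methylnaphthalen-2-yl}ethan-1-one F6.
- MnO2 in CH2Cl2 oxidizes the benzylic alcohol of F6 to 16.

**Step 12.** The 1,1-disubstituted alkene may turn over slowly with the electron-poor partner. The ruthenium hydride formed on catalyst decay may move the double bond into conjugation with ring C. The salicylaldehyde and the naphthalenediol may bind the metal. The fallback changes the partner and adds a redox step. Setting out from 16, cross-metathesis with but-3-en-2-ol, a more reactive partner that does not polymerize, gives 3-(7-acetyl-1,8-dihydroxy-6-methylnaphthalen-2-yl)-2-hydroxy-6-[(2E)-4-hydroxy-2-methylpent-2-en-1-yl]benzaldehyde F7. Oxidation of the allylic alcohol with MnO2 returns the route at 18.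

**Step 8.** Acylation may go para to the hydroxyl groups (C4 or C5) instead of ortho, or an O-acetate may persist without rearranging. The fallback reaches the ketone by an ortho-specific formylation and a one-carbon addition, setting out from 11 and returning at 12.
- Casnati–Skattebøl formylation (MgCl2, Et3N, paraformaldehyde) can only occur at C2, the sole free ortho position of a free phenol in 11, and gives 7-(4-chloro-2-methoxyphenyl)-1,8-dihydroxy-3-methylnaphthalene-2-carbaldehyde F8.
- Excess MeMgBr adds to give 7-(4-chloro-2-methoxyphenyl)-2-(1-hydroxyethyl)-3-methylnaphthalene-1,8-diol F9.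
- MnO2 oxidizes the benzylic alcohol of F9 to 12.

## Further compounds

F1 | step 6 | tert-butyl 8-methoxy-6-methyl-1-oxo-1,2,3,4-tetrahydronaphthalene-2-carboxylate (racemic, enolizable) | COc1cc(C)cc2CCC(C(=O)OC(C)(C)C)C(=O)c12
F2 | step 6 | 8-methoxy-6-methyl-3,4-dihydronaphthalen-1(2H)-one | COc1cc(C)cc2CCCC(=O)c12
F3 | step 6 | 2-(4-chloro-2-methoxyphenyl)-8-methoxy-6-methyl-3,4-dihydronaphthalen-1(2H)-one (racemic) | COc1cc(C)cc2CCC(c3ccc(Cl)cc3OC)C(=O)c12
F4 | step 13 | 1-[(1R,2S)-7-(7-acetyl-1,8-dihydroxy-6-methylnaphthalen-2-yl)-1,8-dihydroxy-3-methyl-1,2-dihydronaphthalen-2-yl]ethan-1-one | CC(=O)c1c(C)cc2ccc(-c3ccc4c(c3O)[C@H](O)[C@@H](C(C)=O)C(C)=C4)c(O)c2c1O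
F5 | step 11 | 1-{1,8-dihydroxy-3-methyl-7-[5-(2-methylprop-2-en-1-yl)-2-phenyl-4H-1,3,2-benzodioxaborinin-8-yl]naphthalen-2-yl}ethan-1-one | CC(=O)c1c(C)cc2ccc(-c3ccc(CC(C)=C)c4COB(c5ccccc5)Oc34)c(O)c2c1O
F6 | step 11 | 1-{1,8-dihydroxy-7-[2-hydroxy-3-(hydroxymethyl)-4-(2-methylprop-2-en-1-yl)phenyl]-3-methylnaphthalen-2-yl}ethan-1-one | CC(=O)c1c(C)cc2ccc(-c3ccc(CC(C)=C)c(CO)c3O)c(O)c2c1O
F7 | step 12 | 3-(7-acetyl-1,8-dihydroxy-6-methylnaphthalen-2-yl)-2-hydroxy-6-[(2E)-4-hydroxy-2-methylpent-2-en-1-yl]benzaldehyde (racemic at the carbinol) | CC(O)/C=C(\C)Cc1ccc(-c2ccc3cc(C)c(C(C)=O)c(O)c3c2O)c(O)c1C=O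
F8 | step 8 | 7-(4-chloro-2-methoxyphenyl)-1,8-dihydroxy-3-methylnaphthalene-2-carbaldehyde | O=Cc1c(C)cc2ccc(-c3ccc(Cl)cc3OC)c(O)c2c1O
F9 | step 8 | 7-(4-chloro-2-methoxyphenyl)-2-(1-hydroxyethyl)-3-methylnaphthalene-1,8-diol (racemic) | CC(O)c1c(C)cc2ccc(-c3ccc(Cl)cc3OC)c(O)c2c1O
A1 | alternative 1 | endo-acetyl 3'-bromo-1',4'-epoxy-1',2',3',4'-tetrahydronaphthalene adduct, tris(allyl ether) | CC(=O)c1c(C)cc2ccc(-c3ccc4c(c3OCC=C)[C@@H]5[C@H](C(C)=O)[C@](C)(Br)[C@H]4O5)c(OCC=C)c2c1OCC=C
A2 | alternative 1 | (Z)-4-bromopent-3-en-2-one | CC(=O)/C=C(/C)Br
A3 | alternative 1 | 1-{1,8-bis(allyloxy)-7-[4-(allyloxy)-2-benzofuran-5-yl]-3-methylnaphthalen-2-yl}ethan-1-one (ring-C isobenzofuran) | CC(=O)c1c(C)cc2ccc(-c3ccc4cocc4c3OCC=C)c(OCC=C)c2c1OCC=C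
A4 | alternative 2 | C2-symmetric bis[(1S,2R)-2-acetyl-1,8-dihydroxy-3-methyl-1,2-dihydronaphthalen-7-yl] | Oc1c(-c2ccc3c(c2O)[C@@H](O)[C@H](C(C)=O)C(C)=C3)ccc2c1[C@@H](O)[C@H](C(C)=O)C(C)=C2
A5 | alternative 2 | 2,2'-dihydroxy-4,4'-bis[(2E)-2-methyl-4-oxopent-2-en-1-yl]biphenyl-3,3'-dicarbaldehyde | CC(=O)/C=C(\C)Cc1ccc(-c2ccc(C/C(C)=C/C(C)=O)c(C=O)c2O)c(O)c1C=O
A6 | alternative 3 | 8,8'-bis-O-(tert-butyldimethylsilyl) ether of the target | CC(=O)c1c(C)cc2ccc(-c3ccc4c(c3O[Si](C)(C)C(C)(C)C)[C@@H](O)[C@H](C(C)=O)C(C)=C4)c(O[Si](C)(C)C(C)(C)C)c2c1O
A7 | alternative 3 | (1'S,2'R) anti-aldol diene with aryl vinyl and isopropenyl groups, bis-silyl ether | CC(=O)c1c(C)cc2ccc(-c3ccc(C=C)c([C@@H](O)[C@H](C(C)=O)C(C)=C)c3O[Si](C)(C)C(C)(C)C)c(O[Si](C)(C)C(C)(C)C)c2c1O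
A8 | alternative 3 | 4-methylpent-4-en-2-one | CC(=C)CC(C)=O
A9 | alternative 3 | 3-[7-acetyl-1-(tert-butyldimethylsilyloxy)-8-hydroxy-6-methylnaphthalen-2-yl]-2-(tert-butyldimethylsilyloxy)-6-vinylbenzaldehyde | CC(=O)c1c(C)cc2ccc(-c3ccc(C=C)c(C=O)c3O[Si](C)(C)C(C)(C)C)c(O[Si](C)(C)C(C)(C)C)c2c1O
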